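The data are simulated for an exercise, noise included.

Of the amounts charged I watch the nucleophile, 1.5 equiv in ochre and amber, rather than the free base.

all flasks: electrophile 0.25 M
- ochre: nucleophile 1.5 equiv; free base 4.1 equiv; run made earlier
- amber: nucleophile 1.5 equiv; free base 6.1 equiv; run made earlier
- south-west: nucleophile 1.50 equiv; free base 3.90 equiv; time 6.0 min
- north-west: nucleophile 1.50 equiv; free base 3.00 equiv; time 6.0 min

| run | time / min | electrophile / % | target / % |
|---|---|---|---|
| ochre | 0.833 | 38.5 | 36.5 |
| ochre | 2.00 | 24.6 | 31.7 |
| ochre | 4.00 | 15.2 | 31.3 |
| ochre | 6.00 | 8.8 | 32.1 |
| amber | 1.50 | 29.0 | 33.6 |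
| amber | 3.00 | 17.2 | 31.1 |
| amber | 5.00 | 10.3 | 32.5 |
| amber | 6.00 | 8.2 | 32.8 |

(scatter of a reading: 0.5 percentage points)

* part of the electrophile that has reacted at the end, south-west
* part of the electrophile that has reacted at the end, north-west
* what raising the equivalents of free base from its lowest to its highest value here does to the part of the electrophile that has reacted (changes below 5 percentage points count as none) (no change / it rises / it falls)

- the numbers in the tables scatter with a standard deviation of 0.5 percentage points

I suppose that each electrophile reacting sets one acid free and that this acid takes a second nucleophile, so each reacted electrophile costs two nucleophiles. Divided by two, the nucleophile equivalents then give the nucleophile ceiling, 75.0 % of the electrophile charged: the most that can react if no free base takes acid. At that cost, with no free base taking acid, the nucleophile is the limiting reagent.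

Ochre has 75.4 % reacted at 2.00 min, close to the ceiling, and then gains 16 points in the next 4.00 min. At 6.00 min ochre stands 16 points above the ceiling and amber 17 points; the two readings differ by 0.6 points, against a scatter of 0.5 points. South-west and north-west have the same ceiling, so I carry ochre's 91.2 % over to south-west and expect a little less for north-west, with the difference inside 5 points.

The forecast says 91 % for south-west, 90 % for north-west and no change, “suggesting a near-zero order in base, or saturation”.

The flasks give 89.7 % for south-west, 88.3 % for north-west and no change, with a change of 1.3 points, so the forecast holds.

    nucleophile + acid set free ⇌ protonated nucleophile, settled at all times (K = 12000 M⁻¹)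
    target ⇌ isomer of the product (K = 1.90, k = 0.0190 s⁻¹)
    acid set free + free base ⇌ salt of the base (K = 300 M⁻¹, k = 6.30 M⁻¹ s⁻¹)
    electrophile + nucleophile ⇌ acid set free + target (K = 1.10, k = 0.110 M⁻¹ s⁻¹)

North-west stands 13 points above its ceiling at 6.0 min. The neighbour of north-west charged with 0.380 equiv of nucleophile has a ceiling of 19.0 % and reaches 33.1 % at the same time, 14 points above it. North-west has not come to rest at 6.0 min: 11.7 % of its electrophile is still there. At 60.0 min south-west reaches 99.0 % and north-west 98.4 %, while in north-west the target goes from 31.2 % to 33.9 % and the isomer of the product from 57.1 % to 64.5 %.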